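Remark on the chemistry: the three alkene geometries are taken as drawn in the target (2Z,4Z,8Z), and locants follow the ansa numbering (C1 = lactam carbonyl, C2–C15 = chain, C16–C21 = arene).

## Analysis of the target

Compound 47 is a 19-membered ansa lactam in which the C1–C15 chain bridges C16 and C20 of a 2-aminohydroquinone (ring C16–C21) in a meta fashion. The chain carries seven stereocentres: C6 (OMe) and C7 (carbamate) are syn, C10 (Me) and C11 (OMe) are syn, C11 and C12 (OMe) are anti, C12 and C14 (Me) are 1,3-anti, and C14 and C15 (benzylic OMe) are syn. C13 is a bare methylene that isolates the C10–C12 triad from the C14–C15 pair, so C12 has no neighbouring handle for substrate control from the east. All three alkenes are Z: the (2Z,4Z)-2-methyldienamide and the trisubstituted C8=C9 bond. The sensitive groups are the air-oxidisable hydroquinone, the primary carbamate on the allylic C7 oxygen, the (Z,Z)-dienamide, which can isomerise, and the benzylic C15 ether. The hard parts are the C12 centre, the two Z-configured alkenes that must be made and kept, and a pentasubstituted arene with nitrogen ortho to oxygen that has to be joined to the chain and closed into a large ring. The plan rests on the arene: the C21 oxygen lies between the two bridgeheads C16 and C20, the C18 oxygen is para to it, and C17 and C19 carry hydrogen. That is the pattern formed when an alkenyl carbene complex, a terminal alkyne and one CO are united in a benzannulation.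

## Retrosynthetic reasoning

**Endgame (47 back to 42).** Hydroquinone 47 is the reduced form of quinone 46, so the last step is a quinone reduction, which keeps the air-sensitive oxidation state out of all earlier steps. Carbamate 46 comes from alcohol 44 through acyl carbamate 45, and 44 from silyl ether 43. The carbamate goes on late because its acidic NH2 would not survive the base-mediated steps. Quinone 43 is cut back to phenol 42: one oxidation should turn the 4-methoxyphenol into the quinone and also remove the N-benzyl group, so the nitrogen protecting group costs no separate step.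

**Arene and macrocycle (42 back to 40).** In 42 the bonds C18–C19, C20–C21 and C16–C21 are cut together. This opens the benzene ring and the 19-membered ring at once and leads to the open-chain carbene complex 40, in which C18 is the carbene carbon, C16=C17 its alkenyl group, C19≡C20 a terminal ynamide and C21 a carbonyl ligand. The cut is made here because the arene then needs no separate synthesis, no nitroarene and no aniline acylation, and the C21 phenol and C18 methyl ether come out already differentiated. The forward reaction has to insert the alkyne with C19 at C18, take up CO, and do so intramolecularly.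

**C16=C17 (40 back to 35 and 38).** The alkenyl carbene is cut at C16=C17 into aldehyde 35 and the methyl carbene complex 38 (from 36 via 37). A condensation of the acidic methyl group of 38 is the only way to install the carbene that tolerates an ynamide, a dienamide and silyl ethers; it has to be the last step before the key step.

**N–C20 (35 back to 32).** Aldehyde 35 comes from alcohol 34, and 34 from the silylated ynamide 33 by one desilylation that frees both the alkyne and the C16 hydroxyl. Ynamide 33 is cut at the N–C(sp) bond to the secondary amide 32. The nitrogen must stay substituted because a secondary ynamide would tautomerise, and a 4-methoxybenzyl group is chosen because the quinone-forming oxidant removes it.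

**C3–C4 (32 back to 25 and 30).** The (2Z,4Z)-diene is traced to enyne 31 and cut at C3–C4 into terminal alkyne 25 and the (Z)-iodoacrylamide 30. The 2Z geometry is then bought in 30 (from acid 28, alcohol 27, propargyl alcohol 26 and amine 29), and the 4Z geometry comes from a cis-semi-reduction. This is shorter than two successive Z-selective olefinations followed by amidation.

**C6–C7 (25 back to 17 and 20).** Alkyne 25 comes from aldehyde 24, which is reached through Weinreb amides 23 and 22 from aldol adduct 21. Cutting C6–C7 gives (Z)-enal 17 and the glycolate imide 20 (from 18 and 19). A syn glycolate aldol sets both oxygen-bearing centres under auxiliary control, independent of the remote centres in 17.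

**C8=C9 (17 back to 14).** Enal 17 is taken back through alcohol 16 and ester 15 to aldehyde 14 by a Z-selective phosphonate olefination, the most dependable way to a (Z)-2-methylenoate.

**C10–C11 (14 back to 11).** Aldehyde 14 comes from alkene 13 by ozonolysis, 13 from alcohol 12, and 12 from α-methoxy aldehyde 11 by a Z-crotylboration. The syn C10/C11 relationship follows from the Z-crotyl geometry, and the anti C11/C12 relationship is the intrinsic preference of an α-alkoxy aldehyde, so reagent and substrate control should reinforce each other.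

**C12–C13 (11 back to 6 and 9).** C12 has no neighbouring control element, so it is set by an auxiliary: aldehyde 11 comes from hydrazone 10, which is cut at C12–C13 into iodide 6 and the hydrazone 9 of methoxyacetaldehyde (from 7 and 8). The methoxy group is thus carried in from the start and the aldehyde is released in the next step.

**C14–C15 (6 back to 1 and 2).** Iodide 6 comes from alcohol 5, imide 4 and aldol adduct 3. Cutting C14–C15 gives the propionyl imide 1 and the silyloxy aldehyde 2; a syn aldol sets both centres and leaves C13 as the acyl carbon that becomes the methylene. C16 is carried as a primary silyl ether because a benzyl ether could not be removed once the alkenes and the ynamide are present. C7 is given the bulkier triisopropylsilyl group so that the C16 ether can be cleaved selectively.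

## Alternatives that were turned down

**Alternative 1:** The lactam N–C20 bond is cut and the nitrogen is taken out of the ring, leaving an 18-membered aryl ketone whose oxime A1 carries the hydroxyl anti to the arene. In the forward direction A1 would be O-sulfonylated with a hindered arenesulfonyl chloride, and the anti-periplanar aryl carbon C20 would migrate from C1 to nitrogen, expanding the ring to lactam A2.
- For it: the migration is stereospecific, the nitrogen needs no protecting group because it enters last, and every step belongs to a documented reaction class. On precedent it is stronger than the chosen route.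
- Against it: everything depends on one oxime geometry at a ketone flanked by an ortho-disubstituted arene and a trisubstituted enyne. Such oximes differ little in energy and equilibrate under the rearrangement conditions. The wrong isomer sends the alkenyl carbon to nitrogen, and conjugated oxime sulfonates also fragment to nitriles.
- The carbocycle still needs its own macrocyclisation, the arene must be built as a fully substituted unit with two methyl ethers to remove, and the alkyne of A2 must still be reduced.
- In its place the chosen route offers one step for ring closure plus arene construction, and a phenol/methyl ether pair that a single oxidant converts to the quinone.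

**Alternative 2:** The C11–C12 bond is cut, giving seco dialdehyde A3. In the forward direction SmI2 would reduce both aldehydes to ketyls that couple, forming the bond, both carbinol centres and the ring in diol A4.
- For it: it is the most convergent of the plans, since two halves of similar size are joined by an amide, and the ring closure creates two stereocentres. On convergence it is stronger than the chosen route.
- Against it: four diastereomeric diols are possible and the target needs the anti isomer with one absolute sense. In a 19-membered ring no chelated diketyl geometry enforces this, and the only nearby control element is the C10 methyl group.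
- The conjugated dienamide is itself reducible by SmI2. The diol would then have to be O-methylated twice next to an anilide N–H and a carbamate NH2 that are more acidic than the hydroxyls.
- The chosen route sets C11 and C12 early, on the small open-chain compounds 11 and 12 under reagent control, and never carries a free diol.

**Alternative 3:** The C4–C5 bond is cut as an alkyne, giving seco diyne A5 with two methyl-capped alkynes. In the forward direction the alkylidyne Mo(≡CC6H4OMe-4)(OSiPh3)3 would exchange the alkyne ends, expel the two methyl caps as a volatile by-product and close the ring to cycloalkyne A6; semi-reduction would then give the 4Z-alkene.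
- For it: ring-closing alkyne metathesis is among the most dependable ways to close large rings, the silanolate catalysts tolerate ethers, silyl ethers and amides, and the 4Z geometry follows from the semi-reduction. On predictability of the ring closure it is clearly stronger than the chosen route, and it is equal on the C4=C5 geometry, which the chosen route also derives from an alkyne (31).
- Against it: the alkyne that reacts is conjugated to an electron-poor Z-enamide on one side and flanked by a propargylic methoxy group on the other, next to a free anilide N–H.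
- The arene has to be made separately as a pentasubstituted aminohydroquinone diether, attached at C15 with stereocontrol and acylated on a hindered aniline, and its two methyl ethers have to be removed at the end.
- The chosen route spends no steps on the arene building block, at the price of an unprecedented key step.

Key step: step 30

## Route

Step 1
Reactants: 1 (R)-4-benzyl-3-propionyl-2-oxazolidinone; 2 (tert-butyldimethylsilyloxy)acetaldehyde
Product: 3 (R)-4-benzyl-3-[(2R,3R)-4-(tert-butyldimethylsilyloxy)-3-hydroxy-2-methylbutanoyl]-2-oxazolidinone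
Conditions: Bu2BOTf, iPr2NEt, CH2Cl2, −78 → 0 °C; then pH 7 buffer, MeOH, H2O2
Reagents that add atoms: none
Why: Evans syn aldol; the Z-boron enolate of 1 should add through a Zimmerman–Traxler chair on the face away from the benzyl group, which sets C14 and C15 syn with the absolute sense fixed by the (R)-auxiliary.

Step 2
Reactants: 3
Product: 4 (R)-4-benzyl-3-[(2R,3R)-4-(tert-butyldimethylsilyloxy)-3-methoxy-2-methylbutanoyl]-2-oxazolidinone
Conditions: Me3OBF4, 1,8-bis(dimethylamino)naphthalene, CH2Cl2, 0 °C → rt
Reagents that add atoms: trimethyloxonium tetrafluoroborate, C[O+](C)C.F[B-](F)(F)F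
Why: O-methylation with Meerwein salt and a non-nucleophilic base is not basic enough for retro-aldol cleavage or silyl migration, so the C15 methyl ether should form without loss of configuration.

Step 3
Reactants: 4
Product: 5 (2S,3R)-4-(tert-butyldimethylsilyloxy)-3-methoxy-2-methylbutan-1-ol
Conditions: LiBH4, MeOH (1 equiv), Et2O, 0 °C
Reagents that add atoms: none
Why: Reductive cleavage of the imide at the exocyclic carbonyl should give the C13 alcohol and return the auxiliary; no stereocentre is touched.

Step 4
Reactants: 5
Product: 6 tert-butyl[(2R,3R)-4-iodo-2-methoxy-3-methylbutoxy]dimethylsilane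
Conditions: I2, PPh3, imidazole, CH2Cl2, 0 °C → rt
Reagents that add atoms: iodine, [I][I]
Why: Appel-type iodination of a primary alcohol; the neutral conditions leave the silyl ether and both stereocentres alone.

Step 5
Reactants: 7 methoxyacetaldehyde; 8 1-amino-2-(methoxymethyl)pyrrolidine (SAMP or RAMP, whichever gives 12S in step 6)
Product: 9 (E)-N-(2-methoxyethylidene)-2-(methoxymethyl)pyrrolidin-1-amine
Conditions: MgSO4, CH2Cl2, 0 °C → rt
Reagents that add atoms: none
Why: Simple hydrazone condensation; the E-hydrazone is the only isomer expected for an aldehyde.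

Step 6
Reactants: 9; 6
Product: 10 Enders hydrazone of (2S,4S,5R)-6-(tert-butyldimethylsilyloxy)-2,5-dimethoxy-4-methylhexanal
Conditions: LiN(iPr)2, THF, 0 °C; then 6, −100 → −20 °C
Reagents that add atoms: none
Why: Enders hydrazone alkylation; the lithium azaenolate is nucleophilic enough for a β-branched primary iodide and is alkylated on the face away from the chelated methoxymethyl arm. By analogy with α-oxygenated Enders hydrazones, the oxygen substituent should be trans to nitrogen in the azaenolate; the auxiliary enantiomer is chosen to give the 12S centre.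

Step 7
Reactants: 10
Product: 11 (2S,4S,5R)-6-(tert-butyldimethylsilyloxy)-2,5-dimethoxy-4-methylhexanal
Conditions: O3, CH2Cl2, −78 °C; then Ar purge
Reagents that add atoms: ozone, [O-][O+]=O
Why: Ozonolytic cleavage of the C=N bond releases the aldehyde at low temperature without acid or base, so the α-methoxy centre should not epimerise; the aldehyde is used crude.

Step 8
Reactants: 11
Product: 12 (3S,4R,5S,7S,8R)-9-(tert-butyldimethylsilyloxy)-5,8-dimethoxy-3,7-dimethylnon-1-en-4-ol
Conditions: cis-but-2-ene, KOt-Bu, n-BuLi, THF, −78 → −45 °C; (+)-Ipc2BOMe [from (−)-α-pinene], −78 °C; BF3·OEt2; then 11, −78 °C; NaOH, H2O2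
Reagents that add atoms: (Z)-crotyldiisopinocampheylborane made in the flask from cis-but-2-ene, C/C=C\CB([C@H]1C[C@H]2C[C@@H]([C@@H]1C)C2(C)C)[C@H]1C[C@H]2C[C@@H]([C@@H]1C)C2(C)C
Why: Brown crotylboration through a closed chair transition state; the Z-crotyl unit gives the C10/C11 syn relationship and the borane from (−)-α-pinene attacks the Re face of the aldehyde, which gives 11R. This is the matched case, since Z-crotylboron reagents intrinsically prefer the anti (Cornforth) relationship to an α-alkoxy group, as required for C11/C12.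

Step 9
Reactants: 12
Product: 13 tert-butyl{[(2R,3S,5S,6R,7S)-2,5,6-trimethoxy-3,7-dimethylnon-8-en-1-yl]oxy}dimethylsilane
Conditions: NaH, MeI, THF/DMF, 0 °C → rt
Reagents that add atoms: iodomethane, CI
Why: Williamson methylation of the only free hydroxyl; the silyl ether is five carbons away, so no silyl migration is possible.

Step 10
Reactants: 13
Product: 14 (2R,3R,4S,6S,7R)-8-(tert-butyldimethylsilyloxy)-3,4,7-trimethoxy-2,6-dimethyloctanal
Conditions: O3, CH2Cl2/MeOH, −78 °C; then PPh3
Reagents that add atoms: ozone, [O-][O+]=O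
Why: Ozonolysis of the only alkene gives the C9 aldehyde; the α-methyl aldehyde is taken on at once to avoid epimerisation at C10.

Step 11
Reactants: 14
Product: 15 methyl (2Z,4S,5R,6S,8S,9R)-10-(tert-butyldimethylsilyloxy)-5,6,9-trimethoxy-2,4,8-trimethyldec-2-enoate
Conditions: methyl 2-[bis(2,2,2-trifluoroethoxy)phosphoryl]propanoate, KN(SiMe3)2, 18-crown-6, THF, −78 °C
Reagents that add atoms: methyl 2-[bis(2,2,2-trifluoroethoxy)phosphoryl]propanoate, COC(=O)C(C)P(=O)(OCC(F)(F)F)OCC(F)(F)F
Why: Still–Gennari olefination; the electron-poor phosphonate with a dissociated potassium counter-ion eliminates under kinetic control and should give the Z-trisubstituted enoate, in which C7 is cis to C10.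

Step 12
Reactants: 15
Product: 16 (2Z,4S,5R,6S,8S,9R)-10-(tert-butyldimethylsilyloxy)-5,6,9-trimethoxy-2,4,8-trimethyldec-2-en-1-ol
Conditions: iBu2AlH, CH2Cl2, −78 °C; Rochelle salt work-up
Reagents that add atoms: none
Why: 1,2-Reduction of the enoate to the allylic alcohol leaves the alkene geometry unchanged.

Step 13
Reactants: 16
Product: 17 (2Z,4S,5R,6S,8S,9R)-10-(tert-butyldimethylsilyloxy)-5,6,9-trimethoxy-2,4,8-trimethyldec-2-enal
Conditions: Dess–Martin periodinane, NaHCO3, CH2Cl2, 0 °C
Reagents that add atoms: none
Why: Buffered Dess–Martin oxidation is neutral and fast, so the Z-enal should not isomerise to the more stable E-isomer; it is used without storage.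

Step 14
Reactants: 18 (R)-4-benzyl-2-oxazolidinone; 19 methoxyacetyl chloride
Product: 20 (R)-4-benzyl-3-(methoxyacetyl)-2-oxazolidinone
Conditions: n-BuLi, THF, −78 °C; then 19
Reagents that add atoms: none
Why: N-acylation of the lithiated oxazolidinone with an acid chloride.

Step 15
Reactants: 20; 17
Product: 21 glycolate aldol adduct: N-acyl oxazolidinone of the C5–C16 chain with C6 OMe and free C7 OH (syn), 8Z
Conditions: Bu2BOTf, Et3N, CH2Cl2, −78 → 0 °C; then 17, −78 → −20 °C; pH 7 buffer, MeOH, H2O2
Reagents that add atoms: none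
Why: Evans syn glycolate aldol; the Z-boron enolate of 20 reacts through a chair transition state under auxiliary control, and the (R)-auxiliary gives the C6/C7 syn pair with the sense of the target. The Z-enal has no α-stereocentre, so there is no mismatch.

Step 16
Reactants: 21
Product: 22 N-methoxy-N-methyl amide of the C5–C16 chain (C7 OH)
Conditions: MeNH(OMe)·HCl, AlMe3, THF, −20 → 0 °C
Reagents that add atoms: N,O-dimethylhydroxylamine hydrochloride, CNOC.Cl
Why: Weinreb transamidation; the aluminium amide, guided by the free β-hydroxyl, attacks the exocyclic carbonyl, removes the auxiliary and avoids reducing a hindered imide later.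

Step 17
Reactants: 22
Product: 23 N-methoxy-N-methyl amide of the C5–C16 chain, C7 triisopropylsilyl ether
Conditions: iPr3SiOTf, 2,6-lutidine, CH2Cl2, 0 °C → rt
Reagents that add atoms: triisopropylsilyl triflate, CC(C)[Si](C(C)C)(C(C)C)OS(=O)(=O)C(F)(F)F
Why: The silyl triflate protects the hindered allylic C7 hydroxyl; the triisopropylsilyl group is chosen so that the primary C16 silyl ether can be cleaved later in its presence.

Step 18
Reactants: 23
Product: 24 C5 aldehyde of the C5–C16 chain
Conditions: iBu2AlH, THF, −78 °C
Reagents that add atoms: none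
Why: Reduction of a Weinreb amide stops at the chelated tetrahedral intermediate and gives the aldehyde on work-up; the α-methoxy aldehyde is used crude to protect C6.

Step 19
Reactants: 24
Product: 25 terminal alkyne C4–C16 (C4≡C5)
Conditions: dimethyl (1-diazo-2-oxopropyl)phosphonate, K2CO3, MeOH, 0 °C → rt
Reagents that add atoms: dimethyl (1-diazo-2-oxopropyl)phosphonate, COP(=O)(OC)C(=[N+]=[N-])C(C)=O
Why: Ohira–Bestmann (Seyferth–Gilbert) homologation; the mild carbonate conditions are the standard choice for α-alkoxy aldehydes and should leave C6 intact.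

Step 20
Reactants: 26 propargyl alcohol
Product: 27 (Z)-3-iodo-2-methylprop-2-en-1-ol
Conditions: MeMgBr (3 equiv), CuI (10 mol %), THF, −10 °C → rt; then I2, −10 °C
Reagents that add atoms: methylmagnesium bromide, C[Mg]Br; iodine, [I][I]
Why: Copper-catalysed anti-carbomagnesiation of the magnesium alkoxide gives a five-membered chelate with magnesium cis to the oxygen-bearing carbon, and iodinolysis with retention puts iodine cis to CH2OH.

Step 21
Reactants: 27
Product: 28 (Z)-3-iodo-2-methylprop-2-enoic acid
Conditions: TEMPO (cat.), PhI(OAc)2, MeCN/H2O, rt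
Reagents that add atoms: water, O
Why: Oxoammonium oxidation in aqueous acetonitrile takes the primary allylic alcohol through the aldehyde hydrate to the acid under nearly neutral conditions that should preserve the vinyl iodide geometry.

Step 22
Reactants: 28; 29 4-methoxybenzylamine
Product: 30 (Z)-3-iodo-N-(4-methoxybenzyl)-2-methylprop-2-enamide
Conditions: EDC·HCl, HOBt, iPr2NEt, CH2Cl2, 0 °C → rt
Reagents that add atoms: none
Why: Carbodiimide amide coupling through the active ester; acylation at 0 °C should outrun addition–elimination of the amine at the β-iodide.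

Step 23
Reactants: 25; 30
Product: 31 (2Z)-en-4-yne secondary amide C1–C16
Conditions: Pd(PPh3)2Cl2 (5 mol %), CuI (10 mol %), Et3N, THF, rt
Reagents that add atoms: none
Why: Sonogashira coupling of a vinyl iodide proceeds with retention of the Z geometry at room temperature and forms C3–C4 with the amide already in place.

Step 24
Reactants: 31
Product: 32 (2Z,4Z)-dienamide C1–C16, N-(4-methoxybenzyl) secondary amide
Conditions: Zn (activated with Cu(OAc)2 and AgNO3), MeOH/H2O, rt
Reagents that add atoms: none
Why: Activated zinc reduces conjugated enynes to cis-alkenes and stops there, so the 4Z bond should form without over-reduction or change at the trisubstituted alkenes.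

Step 25
Reactants: 32
Product: 33 N-[(trimethylsilyl)ethynyl] ynamide of the C1–C16 chain
Conditions: KN(SiMe3)2, toluene, 0 °C; then phenyl[(trimethylsilyl)ethynyl]iodonium triflate, 0 °C → rt
Reagents that add atoms: phenyl[(trimethylsilyl)ethynyl]iodonium triflate, C[Si](C)(C)C#C[I+]c1ccccc1.[O-]S(=O)(=O)C(F)(F)F
Why: N-alkynylation of an amide anion with an alkynyliodonium salt; the amidate adds to the β-carbon, loss of iodobenzene gives an alkylidene carbene, and a fast 1,2-silyl shift gives the ynamide.

Step 26
Reactants: 33
Product: 34 terminal ynamide with free C16 hydroxyl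
Conditions: Bu4NF, AcOH, THF, 0 °C
Reagents that add atoms: none
Why: Buffered fluoride cleaves the alkynyl C–Si bond and the unhindered primary silyl ether, while the hindered secondary triisopropylsilyl ether at C7 should survive.

Step 27
Reactants: 34
Product: 35 terminal ynamide C16 aldehyde
Conditions: Dess–Martin periodinane, pyridine, CH2Cl2, 0 °C
Reagents that add atoms: none
Why: Buffered Dess–Martin oxidation is non-acidic, which the ynamide needs, and should give the α-methoxy aldehyde without epimerisation at C15; it is used at once.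

Step 28
Reactants: 36 hexacarbonylchromium
Product: 38 pentacarbonyl(1-methoxyethylidene)chromium, via lithium acetylpentacarbonylchromate 37 (not isolated)
Conditions: MeLi, Et2O, 0 °C; then Me3OBF4, H2O/CH2Cl2, 0 °C
Reagents that add atoms: methyllithium, [Li]C; trimethyloxonium tetrafluoroborate, C[O+](C)C.F[B-](F)(F)F
Why: Classical Fischer carbene synthesis: the organolithium adds to a CO ligand and the acyl chromate is O-methylated.

Step 29
Reactants: 38; 35
Product: 40 alkenyl(methoxy)carbene pentacarbonylchromium bearing the terminal N-(4-methoxybenzyl) ynamide (C7 triisopropylsilyl ether), via aldol adduct 39 (not isolated)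
Conditions: 38, n-BuLi, THF, −78 °C; then 35, −78 → −40 °C; then MsCl, Et3N, −40 → 0 °C
Reagents that add atoms: none
Why: Aldol condensation of a Fischer carbene complex: the methyl group of 38 is acidic, its anion adds to the activated α-methoxy aldehyde, and mesylation with amine-induced elimination gives the E-alkenyl carbene. The anion is too weak a base to touch the alkyne C–H or C15.

Step 30
Reactants: 40
Product: 42 ansa 4-methoxyphenol N-(4-methoxybenzyl) lactam (C7 triisopropylsilyl ether), via tricarbonylchromium arene complex 41 (not isolated)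
Conditions: THF (2 mM, slow addition), 55 °C, Ar; then air, rt
Reagents that add atoms: none
Why: Proposed new method: on warming, 40 should lose one CO, the tethered terminal ynamide should coordinate and insert into the Cr=C18 bond with its unsubstituted carbon C19 bonding to C18, and insertion of a CO ligand should then give a chromium-bound dienylketene whose C21 closes onto C16 in a 6π-electrocyclisation, tautomerisation giving the phenol as complex 41, which air decomplexes. The closest known reaction type is the intramolecular Dötz benzannulation of alkenyl carbene complexes carrying a tethered terminal alkyne, which gives meta-bridged cyclophanes; an ynamide as the alkyne partner in such a macrocyclisation has no precedent. The macrocycle is closed end-to-end in the alkyne-insertion event and becomes the 19-membered ansa ring when C16–C21 forms, and the benzene ring is closed by the electrocyclisation of the ketene. No stereocentre is formed and the seven existing ones are spectators. Three selectivities are needed: insertion with C19 rather than C20 at C18, uptake of CO before ring closure, and intramolecular rather than intermolecular reaction. The first is secured by the terminal alkyne, whose substituted carbon ends up next to the CO-derived carbon, and by the polarisation of the ynamide, whose nucleophilic β-carbon C19 meets the electrophilic carbene carbon, while the 17-atom tether is long enough for the meta-bridging mode. The second is favoured by the alkenyl carbene, by the coordinating solvent and by the N-acyl group, which lowers the donor strength of nitrogen so that the inserted intermediate should not rest as a stabilised aminocarbene. The third rests on slow addition into dilute solution.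

Step 31
Reactants: 42
Product: 43 ansa quinone N–H lactam (C7 triisopropylsilyl ether)
Conditions: (NH4)2Ce(NO3)6, MeCN/H2O, 0 °C
Reagents that add atoms: water, O
Why: Oxidative demethylation of the 4-methoxyphenol gives the para-quinone by addition of water at C18 and loss of methanol. The same oxidant cleaves the 4-methoxybenzyl group from the amide nitrogen by benzylic oxidation, a known reaction of N-benzyl amides and imides.

Step 32
Reactants: 43
Product: 44 ansa quinone lactam with free C7 hydroxyl
Conditions: HF·pyridine, pyridine, THF, 0 °C → rt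
Reagents that add atoms: none
Why: Buffered HF removes the secondary silyl ether without the basic conditions that would damage the quinone.

Step 33
Reactants: 44
Product: 46 ansa quinone C7 carbamate, via trichloroacetyl carbamate 45 (not isolated)
Conditions: Cl3CC(O)NCO, CH2Cl2, 0 °C; then neutral Al2O3, rt
Reagents that add atoms: trichloroacetyl isocyanate, O=C=NC(=O)C(Cl)(Cl)Cl
Why: The highly electrophilic isocyanate acylates even a hindered secondary alcohol much faster than the lactam N–H, and the trichloroacetyl group is then hydrolysed on neutral alumina to leave the primary carbamate.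

Step 34
Reactants: 46
Product: 47 target hydroquinone
Conditions: Na2S2O4, EtOAc/H2O, rt, Ar
Reagents that add atoms: none
Why: Dithionite reduces the quinone to the hydroquinone and touches nothing else; isolation under argon prevents re-oxidation.

## Compound list

1 | (R)-4-benzyl-3-propionyl-2-oxazolidinone | CCC(=O)N1[C@H](Cc2ccccc2)COC1=O | starting material
2 | (tert-butyldimethylsilyloxy)acetaldehyde | O=CCO[Si](C)(C)C(C)(C)C | starting material
3 | (R)-4-benzyl-3-[(2R,3R)-4-(tert-butyldimethylsilyloxy)-3-hydroxy-2-methylbutanoyl]-2-oxazolidinone | O=C1OC[C@@H](Cc2ccccc2)N1C(=O)[C@H](C)[C@@H](O)CO[Si](C)(C)C(C)(C)C | intermediate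
4 | (R)-4-benzyl-3-[(2R,3R)-4-(tert-butyldimethylsilyloxy)-3-methoxy-2-methylbutanoyl]-2-oxazolidinone | O=C1OC[C@@H](Cc2ccccc2)N1C(=O)[C@H](C)[C@@H](OC)CO[Si](C)(C)C(C)(C)C | intermediate
5 | (2S,3R)-4-(tert-butyldimethylsilyloxy)-3-methoxy-2-methylbutan-1-ol | OC[C@H](C)[C@@H](OC)CO[Si](C)(C)C(C)(C)C | intermediate
6 | tert-butyl[(2R,3R)-4-iodo-2-methoxy-3-methylbutoxy]dimethylsilane | IC[C@H](C)[C@@H](OC)CO[Si](C)(C)C(C)(C)C | intermediate
7 | methoxyacetaldehyde | COCC=O | starting material
8 | 1-amino-2-(methoxymethyl)pyrrolidine (SAMP or RAMP; the structures of 8–10 do not show the hand of the auxiliary) | COCC1CCCN1N | starting material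
9 | (E)-N-(2-methoxyethylidene)-2-(methoxymethyl)pyrrolidin-1-amine | COC/C=N/N1CCCC1COC | intermediate
10 | Enders hydrazone of (2S,4S,5R)-6-(tert-butyldimethylsilyloxy)-2,5-dimethoxy-4-methylhexanal | COCC1CCCN1/N=C/[C@@H](OC)C[C@H](C)[C@@H](OC)CO[Si](C)(C)C(C)(C)C | intermediate
11 | (2S,4S,5R)-6-(tert-butyldimethylsilyloxy)-2,5-dimethoxy-4-methylhexanal (C11–C16) | O=C[C@@H](OC)C[C@H](C)[C@@H](OC)CO[Si](C)(C)C(C)(C)C | intermediate
12 | (3S,4R,5S,7S,8R)-9-(tert-butyldimethylsilyloxy)-5,8-dimethoxy-3,7-dimethylnon-1-en-4-ol | C=C[C@H](C)[C@@H](O)[C@@H](OC)C[C@H](C)[C@@H](OC)CO[Si](C)(C)C(C)(C)C | intermediate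
13 | tert-butyl{[(2R,3S,5S,6R,7S)-2,5,6-trimethoxy-3,7-dimethylnon-8-en-1-yl]oxy}dimethylsilane | C=C[C@H](C)[C@@H](OC)[C@@H](OC)C[C@H](C)[C@@H](OC)CO[Si](C)(C)C(C)(C)C | intermediate
14 | (2R,3R,4S,6S,7R)-8-(tert-butyldimethylsilyloxy)-3,4,7-trimethoxy-2,6-dimethyloctanal (C9–C16) | O=C[C@H](C)[C@@H](OC)[C@@H](OC)C[C@H](C)[C@@H](OC)CO[Si](C)(C)C(C)(C)C | intermediate
15 | methyl (2Z,4S,5R,6S,8S,9R)-10-(tert-butyldimethylsilyloxy)-5,6,9-trimethoxy-2,4,8-trimethyldec-2-enoate | COC(=O)/C(C)=C\[C@H](C)[C@@H](OC)[C@@H](OC)C[C@H](C)[C@@H](OC)CO[Si](C)(C)C(C)(C)C | intermediate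
16 | (2Z,4S,5R,6S,8S,9R)-10-(tert-butyldimethylsilyloxy)-5,6,9-trimethoxy-2,4,8-trimethyldec-2-en-1-ol | OC/C(C)=C\[C@H](C)[C@@H](OC)[C@@H](OC)C[C@H](C)[C@@H](OC)CO[Si](C)(C)C(C)(C)C | intermediate
17 | (2Z,4S,5R,6S,8S,9R)-10-(tert-butyldimethylsilyloxy)-5,6,9-trimethoxy-2,4,8-trimethyldec-2-enal (C7–C16) | O=C/C(C)=C\[C@H](C)[C@@H](OC)[C@@H](OC)C[C@H](C)[C@@H](OC)CO[Si](C)(C)C(C)(C)C | intermediate
18 | (R)-4-benzyl-2-oxazolidinone | O=C1N[C@H](Cc2ccccc2)CO1 | starting material
19 | methoxyacetyl chloride | COCC(Cl)=O | starting material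
20 | (R)-4-benzyl-3-(methoxyacetyl)-2-oxazolidinone | COCC(=O)N1[C@H](Cc2ccccc2)COC1=O | intermediate
21 | glycolate aldol adduct: N-acyl (R)-4-benzyl-2-oxazolidinone of the C5–C16 chain, C6 OMe and C7 OH syn, 8Z, C16 silyl ether; stereocentres arranged as in 47 | O=C1OC[C@@H](Cc2ccccc2)N1C(=O)[C@H](OC)[C@@H](O)/C(C)=C\[C@H](C)[C@@H](OC)[C@@H](OC)C[C@H](C)[C@@H](OC)CO[Si](C)(C)C(C)(C)C | intermediate
22 | N-methoxy-N-methyl amide of the C5–C16 chain (C7 OH) | CON(C)C(=O)[C@H](OC)[C@@H](O)/C(C)=C\[C@H](C)[C@@H](OC)[C@@H](OC)C[C@H](C)[C@@H](OC)CO[Si](C)(C)C(C)(C)C | intermediate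
23 | N-methoxy-N-methyl amide of the C5–C16 chain, C7 triisopropylsilyl ether | CON(C)C(=O)[C@H](OC)[C@@H](O[Si](C(C)C)(C(C)C)C(C)C)/C(C)=C\[C@H](C)[C@@H](OC)[C@@H](OC)C[C@H](C)[C@@H](OC)CO[Si](C)(C)C(C)(C)C | intermediate
24 | C5 aldehyde of the C5–C16 chain | O=C[C@H](OC)[C@@H](O[Si](C(C)C)(C(C)C)C(C)C)/C(C)=C\[C@H](C)[C@@H](OC)[C@@H](OC)C[C@H](C)[C@@H](OC)CO[Si](C)(C)C(C)(C)C | intermediate
25 | terminal alkyne C4–C16 | C#C[C@H](OC)[C@@H](O[Si](C(C)C)(C(C)C)C(C)C)/C(C)=C\[C@H](C)[C@@H](OC)[C@@H](OC)C[C@H](C)[C@@H](OC)CO[Si](C)(C)C(C)(C)C | intermediate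
26 | propargyl alcohol | C#CCO | starting material
27 | (Z)-3-iodo-2-methylprop-2-en-1-ol | OC/C(C)=C\I | intermediate
28 | (Z)-3-iodo-2-methylprop-2-enoic acid | OC(=O)/C(C)=C\I | intermediate
29 | 4-methoxybenzylamine | COc1ccc(CN)cc1 | starting material
30 | (Z)-3-iodo-N-(4-methoxybenzyl)-2-methylprop-2-enamide | COc1ccc(CNC(=O)/C(C)=C\I)cc1 | intermediate
31 | (2Z)-en-4-yne N-(4-methoxybenzyl) amide C1–C16 | COc1ccc(CNC(=O)/C(C)=C\C#C[C@H](OC)[C@@H](O[Si](C(C)C)(C(C)C)C(C)C)/C(C)=C\[C@H](C)[C@@H](OC)[C@@H](OC)C[C@H](C)[C@@H](OC)CO[Si](C)(C)C(C)(C)C)cc1 | intermediate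
32 | (2Z,4Z)-dienamide C1–C16, N-(4-methoxybenzyl) secondary amide | COc1ccc(CNC(=O)/C(C)=C\C=C/[C@H](OC)[C@@H](O[Si](C(C)C)(C(C)C)C(C)C)/C(C)=C\[C@H](C)[C@@H](OC)[C@@H](OC)C[C@H](C)[C@@H](OC)CO[Si](C)(C)C(C)(C)C)cc1 | intermediate
33 | N-[(trimethylsilyl)ethynyl]-N-(4-methoxybenzyl) dienamide (silyl ynamide) | C[Si](C)(C)C#CN(Cc1ccc(OC)cc1)C(=O)/C(C)=C\C=C/[C@H](OC)[C@@H](O[Si](C(C)C)(C(C)C)C(C)C)/C(C)=C\[C@H](C)[C@@H](OC)[C@@H](OC)C[C@H](C)[C@@H](OC)CO[Si](C)(C)C(C)(C)C | intermediate
34 | terminal ynamide with free C16 hydroxyl | C#CN(Cc1ccc(OC)cc1)C(=O)/C(C)=C\C=C/[C@H](OC)[C@@H](O[Si](C(C)C)(C(C)C)C(C)C)/C(C)=C\[C@H](C)[C@@H](OC)[C@@H](OC)C[C@H](C)[C@@H](OC)CO | intermediate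
35 | terminal ynamide C16 aldehyde | C#CN(Cc1ccc(OC)cc1)C(=O)/C(C)=C\C=C/[C@H](OC)[C@@H](O[Si](C(C)C)(C(C)C)C(C)C)/C(C)=C\[C@H](C)[C@@H](OC)[C@@H](OC)C[C@H](C)[C@@H](OC)C=O | intermediate
36 | hexacarbonylchromium, Cr(CO)6 | O=C=[Cr](=C=O)(=C=O)(=C=O)(=C=O)=C=O | starting material
37 | lithium acetylpentacarbonylchromate | [Li+].CC([O-])=[Cr](=C=O)(=C=O)(=C=O)(=C=O)=C=O | intermediate (not isolated)
38 | pentacarbonyl(1-methoxyethylidene)chromium, (CO)5Cr=C(OMe)CH3 | COC(C)=[Cr](=C=O)(=C=O)(=C=O)(=C=O)=C=O | intermediate
39 | aldol adduct: β-hydroxy carbene complex (C16 carbinol, both epimers) | C#CN(Cc1ccc(OC)cc1)C(=O)/C(C)=C\C=C/[C@H](OC)[C@@H](O[Si](C(C)C)(C(C)C)C(C)C)/C(C)=C\[C@H](C)[C@@H](OC)[C@@H](OC)C[C@H](C)[C@@H](OC)C(O)CC(OC)=[Cr](=C=O)(=C=O)(=C=O)(=C=O)=C=O | intermediate (not isolated)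
40 | open-chain (E)-alkenyl(methoxy)carbene pentacarbonylchromium with terminal N-(4-methoxybenzyl) ynamide, C7 triisopropylsilyl ether | C#CN(Cc1ccc(OC)cc1)C(=O)/C(C)=C\C=C/[C@H](OC)[C@@H](O[Si](C(C)C)(C(C)C)C(C)C)/C(C)=C\[C@H](C)[C@@H](OC)[C@@H](OC)C[C@H](C)[C@@H](OC)/C=C/C(OC)=[Cr](=C=O)(=C=O)(=C=O)(=C=O)=C=O | intermediate
41 | tricarbonylchromium arene complex of phenol 42, Cr(CO)3 bound to ring C16–C21 (written as its two components) | CO[C@H]1[C@@H](OC)C[C@H](C)[C@@H](OC)c2cc(OC)cc(c2O)N(Cc3ccc(OC)cc3)C(=O)/C(C)=C\C=C/[C@H](OC)[C@@H](O[Si](C(C)C)(C(C)C)C(C)C)/C(C)=C\[C@@H]1C.O=C=[Cr](=C=O)=C=O | intermediate (not isolated)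
42 | ansa 4-methoxyphenol N-(4-methoxybenzyl) lactam, C7 triisopropylsilyl ether | CO[C@H]1[C@@H](OC)C[C@H](C)[C@@H](OC)c2cc(OC)cc(c2O)N(Cc3ccc(OC)cc3)C(=O)/C(C)=C\C=C/[C@H](OC)[C@@H](O[Si](C(C)C)(C(C)C)C(C)C)/C(C)=C\[C@@H]1C | intermediate
43 | ansa quinone N–H lactam, C7 triisopropylsilyl ether | CO[C@H]1[C@@H](OC)C[C@H](C)[C@@H](OC)C2=CC(=O)C=C(C2=O)NC(=O)/C(C)=C\C=C/[C@H](OC)[C@@H](O[Si](C(C)C)(C(C)C)C(C)C)/C(C)=C\[C@@H]1C | intermediate
44 | ansa quinone lactam with free C7 hydroxyl | CO[C@H]1[C@@H](OC)C[C@H](C)[C@@H](OC)C2=CC(=O)C=C(C2=O)NC(=O)/C(C)=C\C=C/[C@H](OC)[C@@H](O)/C(C)=C\[C@@H]1C | intermediate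
45 | C7 N-(trichloroacetyl)carbamate of the quinone lactam | CO[C@H]1[C@@H](OC)C[C@H](C)[C@@H](OC)C2=CC(=O)C=C(C2=O)NC(=O)/C(C)=C\C=C/[C@H](OC)[C@@H](OC(=O)NC(=O)C(Cl)(Cl)Cl)/C(C)=C\[C@@H]1C | intermediate (not isolated)
46 | ansa quinone C7 carbamate | CO[C@H]1[C@@H](OC)C[C@H](C)[C@@H](OC)C2=CC(=O)C=C(C2=O)NC(=O)/C(C)=C\C=C/[C@H](OC)[C@@H](OC(N)=O)/C(C)=C\[C@@H]1C | intermediate
47 | CNP0109452.1, (2Z,4Z,6S,7S,8Z,10S,11R,12S,14S,15R) ansa hydroquinone carbamate | CO[C@H]1[C@@H](OC)C[C@H](C)[C@@H](OC)c2cc(O)cc(c2O)NC(=O)/C(C)=C\C=C/[C@H](OC)[C@@H](OC(N)=O)/C(C)=C\[C@@H]1C | target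

## Step count and least certain steps

Total step count: 34. Longest linear sequence: 28 steps (steps 1–4, 6–13, 15–19, 23–27, 29–34, from 1 and 2 to 47).

**Step 30 (key step).** The most likely failure is that the ynamide inserts and the resulting chromium vinylcarbene is stabilised by the nitrogen and never takes up CO. It would then collapse to five-membered-ring products or decompose. Oligomerisation by intermolecular insertion and insertion in the reversed sense are the other risks. All stem from the residual donor character of the ynamide nitrogen and from the entropic cost of the large ring.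

Fallback, known chemistry only, from alkyne 25 back to quinone 43:
- Acid 28 is converted to (Z)-3-iodo-2-methylprop-2-enamide F1 (mixed anhydride, then ammonia), which is coupled with 25 as in step 23 to give primary enynamide F2 and reduced with activated zinc as in step 24 to the primary (2Z,4Z)-dienamide F3.
- Bu4NF frees the C16 alcohol F4, Dess–Martin oxidation gives the C16 aldehyde F5, and condensation with 38 as in step 29 gives the alkenyl carbene complex F6.
- An intermolecular Dötz benzannulation of F6 with trimethylsilylacetylene, a well-established partner, gives the 2-silyl-4-methoxyphenol F7 with silicon at C20.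
- Iododesilylation with ICl gives the iodophenol F8, and O-methylation (MeI, K2CO3) gives the iodo dimethoxyarene F9.
- The 19-membered ring is closed by an intramolecular copper-catalysed amidation of the aryl iodide by the primary amide (CuI, N,N'-dimethylethylenediamine, K2CO3, toluene, 100 °C, high dilution), a ring closure known for this class of ansa lactams, to give the dimethoxyarene macrolactam F10.
- Oxidation of F10 with (NH4)2Ce(NO3)6 gives 43.

**Step 6.** Facial selectivity could be poor if the α-methoxy group chelates lithium and changes the azaenolate geometry, and the substitution at a β-branched iodide could be slow enough for the azaenolate to decompose.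

Fallback from iodide 6 back to aldehyde 11:
- Iodine–lithium exchange (t-BuLi, Et2O, −78 °C) and addition to N-methoxy-N-methyl-2,2-dimethoxyacetamide give the α-keto acetal F11.
- Corey–Bakshi–Shibata reduction with the chiral methyl oxazaborolidine (enantiomer chosen for 12S) and BH3·SMe2, in which the dimethoxymethyl group should act as the large substituent, gives the (S)-α-hydroxy acetal F12.
- NaH/MeI gives the α-methoxy acetal F13.
- Et3SiOTf/2,4,6-collidine followed by water unmasks aldehyde 11 without cleaving the silyl ether.

**Step 25.** The ambident amidate could be alkynylated on oxygen, the alkylidene carbene could insert into a C–H bond instead of rearranging, or the acyclic N-acyl ynamide could be lost by hydration on work-up.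

Fallback from amide 32 back to alcohol 34:
- Trichloroethylene and Cs2CO3 in DMF give the N-(1,2-dichlorovinyl) amide F14.
- PhLi (2.2 equiv, THF, −78 °C), then NH4Cl, eliminates and exchanges chlorine to give the terminal ynamide with the C16 silyl ether F15.
- Bu4NF gives 34.

**Step 29.** The weakly nucleophilic carbene anion may add slowly and reversibly, the amine in the elimination stage may epimerise C15 through γ-deprotonation of the alkenyl carbene, and the product may begin to react with its own alkyne on concentration.

Fallback from 36 and 35 back to 40: a Peterson variant.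
- Me3SiCH2Li is added to 36 and the acyl chromate is methylated with Me3OBF4 to give pentacarbonyl[1-methoxy-2-(trimethylsilyl)ethylidene]chromium F16.
- Deprotonation of F16 with n-BuLi and addition to 35 gives a β-silyl alkoxide that eliminates lithium trimethylsilanolate on warming and gives 40 directly, with no mesylation and no amine.

## Further compounds

F1 | step 30 | (Z)-3-iodo-2-methylprop-2-enamide | NC(=O)/C(C)=C\I
F2 | step 30 | primary (2Z)-en-4-ynamide C1–C16 | NC(=O)/C(C)=C\C#C[C@H](OC)[C@@H](O[Si](C(C)C)(C(C)C)C(C)C)/C(C)=C\[C@H](C)[C@@H](OC)[C@@H](OC)C[C@H](C)[C@@H](OC)CO[Si](C)(C)C(C)(C)C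
F3 | step 30 | primary (2Z,4Z)-dienamide C1–C16 | NC(=O)/C(C)=C\C=C/[C@H](OC)[C@@H](O[Si](C(C)C)(C(C)C)C(C)C)/C(C)=C\[C@H](C)[C@@H](OC)[C@@H](OC)C[C@H](C)[C@@H](OC)CO[Si](C)(C)C(C)(C)C
F4 | step 30 | primary dienamide C16 alcohol | NC(=O)/C(C)=C\C=C/[C@H](OC)[C@@H](O[Si](C(C)C)(C(C)C)C(C)C)/C(C)=C\[C@H](C)[C@@H](OC)[C@@H](OC)C[C@H](C)[C@@H](OC)CO
F5 | step 30 | primary dienamide C16 aldehyde | NC(=O)/C(C)=C\C=C/[C@H](OC)[C@@H](O[Si](C(C)C)(C(C)C)C(C)C)/C(C)=C\[C@H](C)[C@@H](OC)[C@@H](OC)C[C@H](C)[C@@H](OC)C=O
F6 | step 30 | (E)-alkenyl(methoxy)carbene pentacarbonylchromium of the primary dienamide | NC(=O)/C(C)=C\C=C/[C@H](OC)[C@@H](O[Si](C(C)C)(C(C)C)C(C)C)/C(C)=C\[C@H](C)[C@@H](OC)[C@@H](OC)C[C@H](C)[C@@H](OC)/C=C/C(OC)=[Cr](=C=O)(=C=O)(=C=O)(=C=O)=C=O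
F7 | step 30 | open-chain 4-methoxy-2-(trimethylsilyl)phenol (silicon at C20) | NC(=O)/C(C)=C\C=C/[C@H](OC)[C@@H](O[Si](C(C)C)(C(C)C)C(C)C)/C(C)=C\[C@H](C)[C@@H](OC)[C@@H](OC)C[C@H](C)[C@@H](OC)c1cc(OC)cc(c1O)[Si](C)(C)C
F8 | step 30 | open-chain 2-iodo-4-methoxyphenol (iodine at C20) | NC(=O)/C(C)=C\C=C/[C@H](OC)[C@@H](O[Si](C(C)C)(C(C)C)C(C)C)/C(C)=C\[C@H](C)[C@@H](OC)[C@@H](OC)C[C@H](C)[C@@H](OC)c1cc(OC)cc(c1O)I
F9 | step 30 | open-chain iodo 1,4-dimethoxyarene | NC(=O)/C(C)=C\C=C/[C@H](OC)[C@@H](O[Si](C(C)C)(C(C)C)C(C)C)/C(C)=C\[C@H](C)[C@@H](OC)[C@@H](OC)C[C@H](C)[C@@H](OC)c1cc(OC)cc(c1OC)I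
F10 | step 30 | ansa 1,4-dimethoxyarene N–H lactam, C7 triisopropylsilyl ether | CO[C@H]1[C@@H](OC)C[C@H](C)[C@@H](OC)c2cc(OC)cc(c2OC)NC(=O)/C(C)=C\C=C/[C@H](OC)[C@@H](O[Si](C(C)C)(C(C)C)C(C)C)/C(C)=C\[C@@H]1C
F11 | step 6 | α-keto acetal C11–C16 | COC(OC)C(=O)C[C@H](C)[C@@H](OC)CO[Si](C)(C)C(C)(C)C
F12 | step 6 | (S)-α-hydroxy acetal C11–C16 | COC(OC)[C@@H](O)C[C@H](C)[C@@H](OC)CO[Si](C)(C)C(C)(C)C
F13 | step 6 | α-methoxy acetal C11–C16 | COC(OC)[C@@H](OC)C[C@H](C)[C@@H](OC)CO[Si](C)(C)C(C)(C)C
F14 | step 25 | N-[(E)-1,2-dichlorovinyl]-N-(4-methoxybenzyl) dienamide | Cl/C=C(/Cl)N(Cc1ccc(OC)cc1)C(=O)/C(C)=C\C=C/[C@H](OC)[C@@H](O[Si](C(C)C)(C(C)C)C(C)C)/C(C)=C\[C@H](C)[C@@H](OC)[C@@H](OC)C[C@H](C)[C@@H](OC)CO[Si](C)(C)C(C)(C)C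
F15 | step 25 | terminal ynamide with C16 silyl ether | C#CN(Cc1ccc(OC)cc1)C(=O)/C(C)=C\C=C/[C@H](OC)[C@@H](O[Si](C(C)C)(C(C)C)C(C)C)/C(C)=C\[C@H](C)[C@@H](OC)[C@@H](OC)C[C@H](C)[C@@H](OC)CO[Si](C)(C)C(C)(C)C
F16 | step 29 | pentacarbonyl[1-methoxy-2-(trimethylsilyl)ethylidene]chromium | COC(C[Si](C)(C)C)=[Cr](=C=O)(=C=O)(=C=O)(=C=O)=C=O
A1 | alternative 1 | 18-membered aryl ketoxime, hydroxyl anti to the arene | CO[C@H]1[C@@H](OC)C[C@H](C)[C@@H](OC)c2cc(OC)cc(c2OC)/C(=N/O)/C(C)=C\C#C[C@H](OC)[C@@H](O[Si](CC)(CC)CC)/C(C)=C\[C@@H]1C
A2 | alternative 1 | 19-membered (2Z)-en-4-yne lactam, C7 triethylsilyl ether | CO[C@H]1[C@@H](OC)C[C@H](C)[C@@H](OC)c2cc(OC)cc(c2OC)NC(=O)/C(C)=C\C#C[C@H](OC)[C@@H](O[Si](CC)(CC)CC)/C(C)=C\[C@@H]1C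
A3 | alternative 2 | seco dialdehyde (aldehydes at C11 and C12) | O=CC[C@H](C)[C@@H](OC)c1cc(OC)cc(c1OC)NC(=O)/C(C)=C\C=C/[C@H](OC)[C@@H](OC(N)=O)/C(C)=C\[C@H](C)C=O
A4 | alternative 2 | macrocyclic 11,12-diol | O[C@H]1[C@@H](O)C[C@H](C)[C@@H](OC)c2cc(OC)cc(c2OC)NC(=O)/C(C)=C\C=C/[C@H](OC)[C@@H](OC(N)=O)/C(C)=C\[C@@H]1C
A5 | alternative 3 | seco diyne with two methyl-capped alkynes | CC#C[C@H](OC)[C@@H](O[Si](C)(C)C(C)(C)C)/C(C)=C\[C@H](C)[C@@H](OC)[C@@H](OC)C[C@H](C)[C@@H](OC)c1cc(OC)cc(c1OC)NC(=O)/C(C)=C\C#CC
A6 | alternative 3 | 19-membered (2Z)-en-4-yne lactam, C7 tert-butyldimethylsilyl ether | CO[C@H]1[C@@H](OC)C[C@H](C)[C@@H](OC)c2cc(OC)cc(c2OC)NC(=O)/C(C)=C\C#C[C@H](OC)[C@@H](O[Si](C)(C)C(C)(C)C)/C(C)=C\[C@@H]1C
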